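**Overview**

- Cuts: the 3'-O-MOM ether goes last. Before it, C4a–C5 (Claisen) and O1–C2 (oxa-Michael) are cut together, which unfolds rings A and C into a 4-hydroxy-2-pyrone bearing an aryl ynone. That is cut at C4–C4a into an arylpropiolic Weinreb amide (fragment 1) and triacetic acid lactone (fragment 2). The alkyne goes back to an aldehyde, and ring D to an aryl 1,1-dimethylpropargyl ether of 3,4-dihydroxybenzaldehyde.
- Enabling feature: going from C2 through C3, C4, C4a, C8a, C8, C7 and C6 to C5, the nine carbons of rings C and A bear oxygen at alternate positions (C2, C4, C8a, C7, C5). This is a pentaketide chain whose C2 end carries the chromenyl group (rings B and D). An alkyne can stand for C2/C3 and a 2-pyrone for C5 to C8a.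
- Forward order: ring B is purchased. Ring D closes first by a propargyl ether Claisen cascade. The aldehyde is homologated to the alkyne and then the Weinreb amide. The chain is joined at C4–C4a. Rings A and C close together in one operation, and MOM removal ends the route.
- Stereochemistry: there is no stereocentre. The single non-aromatic double bond (C3=C4 of the chromene, ring D) can only be cis within its six-membered ring.

Key step: step 7

Remark: flavone numbering is used for the target and chain numbering (ester carbon = C1) for 14. Compounds 13 to 15 are drawn in one tautomeric form each, and the lithium or magnesium salts in which species exist in the flask are not numbered separately.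

**Route**

Step 1
Reactants: 1 3,4-dihydroxybenzaldehyde; 2 3-chloro-3-methylbut-1-yne
Product: 3 3-hydroxy-4-[(2-methylbut-3-yn-2-yl)oxy]benzaldehyde
Conditions: 2 (1.1 equiv), DBU (1.2 equiv), CuCl2·2H2O (1 mol %), MeCN, 0 °C to rt, Ar
Reagents that add atoms: 3-chloro-3-methylbut-1-yne (compound 2), C#CC(C)(C)Cl
Why: Copper-catalysed O-propargylation of a phenol with a tertiary propargylic chloride is the standard entry to aryl 1,1-dimethylpropargyl ethers, and about one equivalent of base should ionise only the 4-OH, which is para to the formyl group and the more acidic of the two.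

Step 2
Reactants: 3 3-hydroxy-4-[(2-methylbut-3-yn-2-yl)oxy]benzaldehyde
Product: 4 3-(methoxymethoxy)-4-[(2-methylbut-3-yn-2-yl)oxy]benzaldehyde
Conditions: MOMCl (1.5 equiv), i-Pr2NEt (2 equiv), CH2Cl2, 0 °C to rt
Reagents that add atoms: chloromethyl methyl ether (MOMCl), COCCl
Why: Standard MOM ether formation (O-alkylation of the remaining phenol) masks the acidic OH before the thermal step and the later base and organolithium steps, and aldehyde and alkyne are inert to it.

Step 3
Reactants: 4 3-(methoxymethoxy)-4-[(2-methylbut-3-yn-2-yl)oxy]benzaldehyde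
Product: 7 8-(methoxymethoxy)-2,2-dimethyl-2H-chromene-6-carbaldehyde, via allenylphenol 5 (not isolated), via ortho-quinone methide 6 (not isolated)
Conditions: PhNEt2, 190 °C, Ar
Reagents that add atoms: none
Why: The thermal aryl propargyl ether Claisen rearrangement can only go to the one free ortho carbon and should give allenylphenol 5 after tautomerisation; its 1,5-hydrogen shift to the (Z)-quinone methide 6 and oxa-6π electrocyclisation then close ring D, a cascade that is the usual route to 2,2-dimethyl-2H-chromenes and tolerates a para formyl group.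

Step 4
Reactants: 7 8-(methoxymethoxy)-2,2-dimethyl-2H-chromene-6-carbaldehyde; 8 dimethyl (1-diazo-2-oxopropyl)phosphonate
Product: 9 6-ethynyl-8-(methoxymethoxy)-2,2-dimethyl-2H-chromene
Conditions: 8 (1.3 equiv), K2CO3 (2 equiv), MeOH, 0 °C to rt
Reagents that add atoms: dimethyl (1-diazo-2-oxopropyl)phosphonate (compound 8), CC(=O)C(=[N+]=[N-])P(=O)(OC)OC
Why: In the Ohira–Bestmann variant of the Seyferth–Gilbert homologation, methanolysis of 8 releases the diazomethylphosphonate anion, which should turn the non-enolisable aryl aldehyde into the terminal alkyne under mild base that leaves the MOM ether and the chromene untouched.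

Step 5
Reactants: 9 6-ethynyl-8-(methoxymethoxy)-2,2-dimethyl-2H-chromene; 10 N-methoxy-N-methylcarbamoyl chloride
Product: 11 N-methoxy-3-[8-(methoxymethoxy)-2,2-dimethyl-2H-chromen-6-yl]-N-methylprop-2-ynamide (fragment 1)
Conditions: n-BuLi (1.05 equiv), THF, −78 °C; then 10 (1.2 equiv), −78 to 0 °C; aq NH4Cl
Reagents that add atoms: N-methoxy-N-methylcarbamoyl chloride (compound 10), CON(C)C(=O)Cl
Why: Acylation of a lithium acetylide with a carbamoyl chloride is the standard preparation of alkynyl Weinreb amides, and one equivalent of n-BuLi at low temperature should remove only the alkyne proton, by far the most acidic one.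

Step 6
Reactants: 11 N-methoxy-3-[8-(methoxymethoxy)-2,2-dimethyl-2H-chromen-6-yl]-N-methylprop-2-ynamide; 12 triacetic acid lactone (4-hydroxy-6-methyl-2H-pyran-2-one, fragment 2)
Product: 13 4-hydroxy-6-{4-[8-(methoxymethoxy)-2,2-dimethyl-2H-chromen-6-yl]-2-oxobut-3-yn-1-yl}-2H-pyran-2-one
Conditions: 12 (1.3 equiv), LiN(i-Pr)2 (2.7 equiv), THF, −78 °C; then 11, −78 to −40 °C; AcOH, −78 °C, then pH 4 buffer
Reagents that add atoms: none
Why: C-acylation of the O,C-dilithio derivative of a 4-hydroxy-6-methyl-2-pyrone at its 6-methyl carbon is established dianion chemistry, and a Weinreb amide is used as acyl donor (Weinreb ketone synthesis) because its chelated tetrahedral adduct should persist until the quench, so the ynone never meets the dianion.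

Step 7
Reactants: 13 4-hydroxy-6-{4-[8-(methoxymethoxy)-2,2-dimethyl-2H-chromen-6-yl]-2-oxobut-3-yn-1-yl}-2H-pyran-2-one
Product: 16 3'-O-MOM Yinyanghuo E, via triketo ester 14 (not isolated), via acylphloroglucinol ynone 15 (not isolated)
Conditions: Mg(OMe)2 (5 equiv), MeOH, 65 °C, Ar; then AcOH, 40 °C
Reagents that add atoms: methanol, CO (its methoxy group enters the not-isolated ester 14 and leaves again when ring A closes; none of its atoms remain in 16)
Why: Proposed new method: Methoxide should open the 2-pyrone of 13 at its lactone carbonyl to the magnesium-bound triketo ester 14, whose methylene between the C5 and C7 ketones (the future C4a) attacks the ester carbonyl (the future C5) in a Claisen condensation; enolisation then gives the 2,4,6-trihydroxyphenyl ynone 15, and one of its two equivalent ortho hydroxyls adds to the aryl-bearing alkyne carbon (the future C2). The closest known reaction types are the Mg(OMe)2-induced Claisen folding of 6-(acylmethyl)-4-hydroxy-2-pyrones and 3,5,7-triketo esters to acylphloroglucinols and the 6-endo cyclisation of 2-hydroxyaryl ynones to flavones, and what is untested is their union on a pyrone that already carries the ynone. Ring A closes 6-exo-trig through the C4a–C5 bond and ring C closes 6-endo-dig through the O1–C2 bond, or by addition-elimination if methoxide has first added reversibly to the ynone, in which case the acetic acid treatment completes the closure. No stereocentre is formed. The step needs Claisen rather than aldol closure (attack of the ester α-carbon on the C4 ketone would give a resorcylate) and a flavone rather than an aurone: chelation of the enolised chain by magnesium favours the Claisen mode, reversible hetero-Michael addition of methoxide turns the C4 carbonyl into a vinylogous ester that is a poor aldol acceptor, and displacement at the β-carbon can lead only to the six-membered ring. The substrate suits the fold because the alkyne brings C2 in at the flavone oxidation level and the lactone brings in ring A with its hydroxyls free, so neither an oxidation nor a phenol deprotection is needed beside the chromene, and closure of O1–C2 before C4a–C5 would form the same two bonds.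

Step 8
Reactants: 16 3'-O-MOM Yinyanghuo E
Product: 17 Yinyanghuo E
Conditions: 3 M aq HCl, MeOH, 50 °C
Reagents that add atoms: none
Why: Acid-catalysed acetal exchange with methanol (MOM ether cleavage) should free the 3'-hydroxyl under conditions that flavones and 2,2-dimethyl-2H-chromenes normally survive.

**Compound list**

1 | 3,4-dihydroxybenzaldehyde | O=Cc1ccc(O)c(O)c1 | starting material
2 | 3-chloro-3-methylbut-1-yne | C#CC(C)(C)Cl | starting material
3 | 3-hydroxy-4-[(2-methylbut-3-yn-2-yl)oxy]benzaldehyde | C#CC(C)(C)Oc1ccc(C=O)cc1O | intermediate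
4 | 3-(methoxymethoxy)-4-[(2-methylbut-3-yn-2-yl)oxy]benzaldehyde | C#CC(C)(C)Oc1ccc(C=O)cc1OCOC | intermediate
5 | 4-hydroxy-3-(methoxymethoxy)-5-(3-methylbuta-1,2-dien-1-yl)benzaldehyde (allenylphenol, formed in the flask, not isolated) | CC(C)=C=Cc1cc(C=O)cc(OCOC)c1O | intermediate
6 | (3Z)-5-(methoxymethoxy)-3-(3-methylbut-2-en-1-ylidene)-4-oxocyclohexa-1,5-diene-1-carbaldehyde (ortho-quinone methide, formed in the flask, not isolated) | CC(C)=C/C=C1/C=C(C=O)C=C(OCOC)C1=O | intermediate
7 | 8-(methoxymethoxy)-2,2-dimethyl-2H-chromene-6-carbaldehyde | CC1(C)C=Cc2cc(C=O)cc(OCOC)c2O1 | intermediate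
8 | dimethyl (1-diazo-2-oxopropyl)phosphonate | CC(=O)C(=[N+]=[N-])P(=O)(OC)OC | starting material
9 | 6-ethynyl-8-(methoxymethoxy)-2,2-dimethyl-2H-chromene | CC1(C)C=Cc2cc(C#C)cc(OCOC)c2O1 | intermediate
10 | N-methoxy-N-methylcarbamoyl chloride | CON(C)C(=O)Cl | starting material
11 | N-methoxy-3-[8-(methoxymethoxy)-2,2-dimethyl-2H-chromen-6-yl]-N-methylprop-2-ynamide | CC1(C)C=Cc2cc(C#CC(=O)N(C)OC)cc(OCOC)c2O1 | intermediate
12 | triacetic acid lactone (4-hydroxy-6-methyl-2H-pyran-2-one) | CC1=CC(O)=CC(=O)O1 | starting material
13 | 4-hydroxy-6-{4-[8-(methoxymethoxy)-2,2-dimethyl-2H-chromen-6-yl]-2-oxobut-3-yn-1-yl}-2H-pyran-2-one | CC1(C)C=Cc2cc(C#CC(=O)CC3=CC(O)=CC(=O)O3)cc(OCOC)c2O1 | intermediate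
14 | methyl 9-[8-(methoxymethoxy)-2,2-dimethyl-2H-chromen-6-yl]-3,5,7-trioxonon-8-ynoate (formed in the flask, not isolated) | CC1(C)C=Cc2cc(C#CC(=O)CC(=O)CC(=O)CC(=O)OC)cc(OCOC)c2O1 | intermediate
15 | 3-[8-(methoxymethoxy)-2,2-dimethyl-2H-chromen-6-yl]-1-(2,4,6-trihydroxyphenyl)prop-2-yn-1-one (formed in the flask, not isolated) | CC1(C)C=Cc2cc(C#CC(=O)c3c(O)cc(O)cc3O)cc(OCOC)c2O1 | intermediate
16 | 3'-O-MOM Yinyanghuo E, 5,7-dihydroxy-2-[8-(methoxymethoxy)-2,2-dimethyl-2H-chromen-6-yl]-4H-chromen-4-one | CC1(C)C=Cc2cc(-c3cc(=O)c4c(O)cc(O)cc4o3)cc(OCOC)c2O1 | intermediate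
17 | Yinyanghuo E, 5,7-dihydroxy-2-(8-hydroxy-2,2-dimethyl-2H-chromen-6-yl)-4H-chromen-4-one | CC1(C)C=Cc2cc(-c3cc(=O)c4c(O)cc(O)cc4o3)cc(O)c2O1 | target

**Count**

Total step count: 8. Longest linear sequence: 8 steps (1 to 17).

**Steps most likely to fail**

1. Step 7 (proposed new method). The unmasked chain may close in the aldol mode instead of the Claisen mode. Methoxide may add to the ynone and stall, or cleave the chain by retro-Claisen fragmentation. The oxygen may also close 5-exo.
Fallback with known chemistry, setting out from alkyne 9 and coming back at target 17. Commercial 2,4,6-trihydroxybenzaldehyde (O=Cc1c(O)cc(O)cc1O) would be fully protected with MOMCl and NaH in DMF to 2,4,6-tris(methoxymethoxy)benzaldehyde F1. The lithium acetylide of 9 (n-BuLi, THF, −78 °C) would add to F1 to give the racemic propargylic alcohol F2. Oxidation with MnO2 in CH2Cl2 should give the aryl ynone F3. Conjugate addition of diethylamine in EtOH at rt should give the (E)-enaminone F4, whose geometry does not matter for what follows. Treatment with 3 M HCl in MeOH at 50 °C should remove all four MOM groups. The freed ortho hydroxyl then displaces diethylamine by addition-elimination, which can only form the six-membered ring C, and 17 results directly.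

2. Step 6. The dilithio lactone or diisopropylamine may add in conjugate fashion to the alkynyl amide. Conversion may be poor because the dianion aggregates and is sparingly soluble. The ynone may decompose on acidification.
Fallback setting out from alkyne 9 and coming back at pyrone 13. Lithiation of 9 (n-BuLi, THF, −78 °C) and formylation with DMF would give the arylpropynal F5. Aldol addition of the dilithio derivative of 12 (LiN(i-Pr)2, THF, −78 °C) to the aldehyde, a 1,2-addition that is well established for this dianion, should give the racemic propargylic alcohol F6. Oxidation with Dess–Martin periodinane in CH2Cl2 should then give 13, so the C4–C4a bond is made by aldol addition and oxidation instead of acylation.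

3. Step 1. Site selectivity may be lost (etherification of the 3-OH or of both hydroxyls). The catechol may also chelate or be oxidised by the copper catalyst and stall the catalytic cycle.
Fallback setting out from 1 and coming back at 4. Benzylation with BnBr, NaHCO3 and NaI in DMF at 40 °C, selective for the 4-OH, would give 4-(benzyloxy)-3-hydroxybenzaldehyde F7. MOMCl and i-Pr2NEt in CH2Cl2 would give 4-(benzyloxy)-3-(methoxymethoxy)benzaldehyde F8. Hydrogenolysis (H2, Pd/C, EtOAc, rt, stopped at full debenzylation) would give 4-hydroxy-3-(methoxymethoxy)benzaldehyde F9. This monophenol would then be etherified with 2 under the conditions of step 1 (DBU, catalytic CuCl2·2H2O, MeCN, 0 °C) to give 4 with no selectivity question left.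

**Further compounds**

F1 | step 7 | 2,4,6-tris(methoxymethoxy)benzaldehyde | COCOc1cc(OCOC)c(C=O)c(OCOC)c1
F2 | step 7 | 3-[8-(methoxymethoxy)-2,2-dimethyl-2H-chromen-6-yl]-1-[2,4,6-tris(methoxymethoxy)phenyl]prop-2-yn-1-ol (racemic) | COCOc1cc(OCOC)c(C(O)C#Cc2cc3C=CC(C)(C)Oc3c(OCOC)c2)c(OCOC)c1
F3 | step 7 | 3-[8-(methoxymethoxy)-2,2-dimethyl-2H-chromen-6-yl]-1-[2,4,6-tris(methoxymethoxy)phenyl]prop-2-yn-1-one | COCOc1cc(OCOC)c(C(=O)C#Cc2cc3C=CC(C)(C)Oc3c(OCOC)c2)c(OCOC)c1
F4 | step 7 | (E)-3-(diethylamino)-3-[8-(methoxymethoxy)-2,2-dimethyl-2H-chromen-6-yl]-1-[2,4,6-tris(methoxymethoxy)phenyl]prop-2-en-1-one | COCOc1cc(OCOC)c(C(=O)/C=C(/N(CC)CC)c2cc3C=CC(C)(C)Oc3c(OCOC)c2)c(OCOC)c1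
F5 | step 6 | 3-[8-(methoxymethoxy)-2,2-dimethyl-2H-chromen-6-yl]prop-2-ynal | CC1(C)C=Cc2cc(C#CC=O)cc(OCOC)c2O1
F6 | step 6 | 4-hydroxy-6-{2-hydroxy-4-[8-(methoxymethoxy)-2,2-dimethyl-2H-chromen-6-yl]but-3-yn-1-yl}-2H-pyran-2-one (racemic) | CC1(C)C=Cc2cc(C#CC(O)CC3=CC(O)=CC(=O)O3)cc(OCOC)c2O1
F7 | step 1 | 4-(benzyloxy)-3-hydroxybenzaldehyde | O=Cc1ccc(OCc2ccccc2)c(O)c1
F8 | step 1 | 4-(benzyloxy)-3-(methoxymethoxy)benzaldehyde | COCOc1cc(C=O)ccc1OCc1ccccc1
F9 | step 1 | 4-hydroxy-3-(methoxymethoxy)benzaldehyde | COCOc1cc(C=O)ccc1O
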